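All runs were generated by integration with constants of no real substance, noise included.

Over a few minutes of stirring at constant temperature, a single-handed free catalyst works through a racemate with a solid reagent, and I follow what is left of the two mirror-image substrates.

all flasks: free catalyst 0.76 mol%

| run | left-handed substrate | right-handed substrate | solid reagent | remark | time |
|---|---|---|---|---|---|
| Tuesday's | 0.070 M | 0.070 M | 1.2 equiv | run made earlier |  |
| Saturday's | 0.11 M | 0.11 M | 1.2 equiv | run made earlier |  |
| Thursday's | 0.050 M | 0.050 M | 2.4 equiv | run made earlier |  |
| maple | 0.050 M | 0.050 M | 1.20 equiv |  | 4.0 min |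
| birch | 0.050 M | 0.050 M | 1.20 equiv |  | 15 min |

| run | time / min | right-handed substrate / % | left-handed substrate / % |
|---|---|---|---|
| Tuesday's | 0.167 | 51.3 | 50.3 |
| Tuesday's | 0.500 | 50.7 | 48.8 |
| Tuesday's | 0.833 | 47.5 | 46.8 |
| Tuesday's | 1.33 | 49.2 | 43.4 |
| Tuesday's | 2.00 | 49.8 | 42.8 |
| Tuesday's | 2.50 | 48.7 | 38.7 |
| Tuesday's | 3.00 | 50.7 | 39.5 |
| Saturday's | 0.167 | 50.3 | 49.3 |
| Saturday's | 0.500 | 49.9 | 48.2 |
| Saturday's | 0.833 | 51.0 | 49.2 |
| Saturday's | 1.33 | 51.5 | 44.4 |
| Saturday's | 2.00 | 50.2 | 40.7 |
| Saturday's | 2.50 | 51.9 | 39.0 |
| Saturday's | 3.00 | 49.1 | 37.9 |
| Thursday's | 0.250 | 50.4 | 49.2 |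
| Thursday's | 0.500 | 52.5 | 48.6 |
| Thursday's | 0.833 | 49.8 | 47.4 |
| Thursday's | 1.50 | 51.0 | 43.1 |
| Thursday's | 3.00 | 48.3 | 38.8 |

(scatter of a reading: 1 percentage point)

1. the winner by excess of right-handed substrate over left-handed substrate among what is left of the two; "neither" if no more than 2 percentage points parts them (maple / birch / neither)
2. excess of right-handed substrate over left-handed substrate among what is left of the two at the end, maple
3. excess of right-handed substrate over left-handed substrate among what is left of the two at the end, birch

- free catalyst is single-handed; left-handed substrate and right-handed substrate are mirror images of each other, charged as a racemate, each of them at the stated concentration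
- solid reagent is a solid; its amount is given per volume of the solution
- what was read earlier has a scatter of 1 percentage point, one standard deviation
- at the start none of the solid reagent is in solution
- an excess is the difference of the two amounts in percent of their sum
- an excess is below zero if the other one leads

After 3.00 min the right-handed substrate stands at 50.7% on Tuesday's run, while the left-handed substrate has fallen from 0.5 of the pair's charge to 39.5%. Saturday's run has 1.57 times Tuesday's concentration and reads 37.9%. Thursday's run has 2.4 equiv of solid reagent against 1.2 equiv and reads 38.8%. More substrate and more reagent leave the fraction lost unchanged within the scatter of 1 percentage point.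

A fixed fraction looks like first order, but the loading is 0.76 mol% in each run, so the catalyst rises with the charge. A fixed fraction per minute therefore means a fixed rate per catalyst, which I read as near zero order in substrate, with some dissolved concentration staying put whatever the solid.

I carry the consumption slope, the fraction of the pair's charge lost as left-handed substrate per minute at this loading, 0.0376 min⁻¹, and I expect it to scale with loading.

For maple, 4.0 min on this slope leaves 0.350 of left-handed substrate, an excess of 17.7%. For birch the line reaches zero at 13.3 min, before 15 min, so the line gives me no number for birch, and I commit to birch as the winner.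

The forecast names birch, with 18% for maple and, “Allowing for a slowing tail”, 85% for birch.

The flasks give birch as the winner, with 18.3% for maple and 76.4% for birch.

    free catalyst + left-handed substrate ⇌ catalyst intermediate A (K = 60.5 M⁻¹, k = 53800 M⁻¹ min⁻¹)
    partner + catalyst intermediate A → free catalyst + left-handed product (k = 1190 M⁻¹ min⁻¹)
    free catalyst + right-handed substrate ⇌ catalyst intermediate B (K = 14.0 M⁻¹, k = 13800 M⁻¹ min⁻¹)
    partner + catalyst intermediate B → free catalyst + right-handed product (k = 36.0 M⁻¹ min⁻¹)
    solid reagent ⇌ partner, rate k5*(cs5 - [partner]) while solid is left; crystals form when [partner] > cs5 (solubility = 18.0 mM, k = 2.66 min⁻¹)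
    free catalyst ⇌ dormant form (K = 0.354, k = 0.139 min⁻¹)

The gap between birch and maple is the difference in time: with maple's time in place of its own, birch reads 18.3% instead of 76.4%. In maple the partner stands at 0.0163 M after 2.00 min and 0.0165 M after 4.00 min, the steady dissolved concentration that I read from the runs. Scaled to 0.3 mol% of free catalyst, the slope gives a neighbour of maple, otherwise the same flask, a loss of 0.0593 in 4.0 min, an excess of 6.30%; that flask stands at 7.17%.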